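If free catalyst dies by a first-order step while it also enters the round by a step first-order in starting material, conversion and death can be set against each other and integrated in closed form, with time dropped out.

    starting material + free catalyst ⇌ catalyst intermediate A (K1 = 8.8 M⁻¹, k1 = 1100 M⁻¹ s⁻¹)
    catalyst intermediate A → catalyst intermediate B (k2 = 460 s⁻¹)
    reagent + catalyst intermediate B → catalyst intermediate C (k3 = 7800 M⁻¹ s⁻¹)
    catalyst intermediate C → catalyst intermediate D (k4 = 82 s⁻¹)
    catalyst intermediate D ⇌ free catalyst + product (K5 = 0.040 M, k5 = 84 s⁻¹)
    free catalyst → spent catalyst (k6 = 0.041 s⁻¹)

| flask | starting material | reagent | free catalyst | time |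
|---|---|---|---|---|
| Monday's | 0.098 M | 0.700 equiv | 0.1 mol% | 80 s |
| Saturday's | 0.098 M | 0.700 equiv | 0.15 mol% | 80 s |
| Friday's | 0.098 M | 0.700 equiv | 0.25 mol% | 80 s |
| Tuesday's | 0.098 M | 0.700 equiv | 0.3 mol% | 80 s |
| Sunday's | 0.098 M | 0.700 equiv | 0.5 mol% | 80 s |

- amount of product at the end, in percent of the starting material charged for Monday's, Saturday's, Friday's, Tuesday's, Sunday's, in this order
- the shape of the row from first to last (falls, then rises / rises, then falls / hardly changes / falls all the way / rises all the way)

- "hardly changes" means that all values lie within two and a half points (for a concentration: within two and a half percent of the largest)
- run time (Monday's): 80 s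

One turn of the round takes one starting material and one reagent, and the charge is 0.700 equiv, so the reagent is the limiting reagent and the converted fraction stops at 0.7. The open question is whether the catalyst lasts that far.

Let u be the fraction of starting material left and z the spent catalyst as a fraction of the starting material charged. Free catalyst dies at the constant 0.041 s⁻¹. It enters the first step at the forward constant times the starting concentration times u, and catalyst intermediate A goes on rather than falls back with the share

 share = 460 s⁻¹ / (460 s⁻¹ + 1100 M⁻¹ s⁻¹ / 8.8 M⁻¹) = 0.786

With catalyst intermediate A taken in steady state, both rates carry the same free catalyst, which cancels, and integration gives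

 z = death constant / (share × forward constant × starting concentration) × ln(starting fraction / u)

Which numbers must be good? A percent of error on the death constant is a percent on z. On the forward constant, with the equilibrium constant of the first step held, the error on z is 78.6% of that percent, and on the second step's constant or that equilibrium constant it is 21.4% of it. On the reagent charge, which sets the final u, it is 1.94 times that percent. The constants of the third, fourth and fifth steps do not appear: they move the clock, not this ratio. The loading does not appear either.

With those numbers, at u = 0.3:

 z = 0.0484% × ln(1 / 0.3) = 0.0582%

This is the death bill, the spent catalyst that conversion up to the reagent's limit costs, as a fraction of the starting material charged. It stands below the smallest loading, and Monday's charge is 1.72 times the bill. The reckoning stops here, because it gives no time, so it expects 0.7 provided 80 s suffices.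

The forecast gives 69.2%, 69.98%, 70%, 70%, 70%, shape hardly changes, holding that “catalyst death per unit of product does not depend on loading”. Its small shortfall for Monday's is its own figure, not one from the reckoning above.

The flasks give 69.3%, 70.0%, 70.0%, 70.0%, 70.0%, shape hardly changes.

In Monday's flask at 80.0 s, free catalyst enters the first step 810 times faster, forward rate alone, than it dies, and at 800 s, with product at 70.0%, spent catalyst stands at 58.3% of the catalyst charged against a bill of 58.2% of that charge. In Sunday's flask the bill comes to 11.6% of the catalyst charged, and spent catalyst at 80.0 s stands at 11.8%.

(The numbers are those of an exercise.)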